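**Retrosynthetic overview**

1. The target is opened to a cyclodecenone β‑hydroxy keto ester (C6 ketone, C8–OH, C14–OAc, isopropyl acrylate on C7). One Evans–Tishchenko reduction with a silyloxyacetaldehyde sets C6, installs the C8 glycolate and frees C6–OH for the cis‑lactone.
2. The ten‑membered ring comes from a four‑atom ring expansion: Grob‑type fragmentation of the C1–C6 ring‑fusion bond of a cis‑fused decalin spiro‑epoxy alcohol. It gives C6=O, the ring‑cis C1=C10 alkene and C14–OH at once; the epoxide is made in the same flask from the C10 ketone with LiCH2Cl.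
3. The decalin ketol comes from an intramolecular indium Barbier allylation (C6–C7) after a catalytic asymmetric vinylogous Mukaiyama aldol (C8–C9).
4. The pieces are the bis(silyl) dienol ether of 2‑acetyl‑5‑methylcyclohexanone (from (S)‑3‑methylcyclohexanone and Ac2O) and a bromo‑enal (from 2,2‑dimethoxyacetaldehyde and isopropyl acrylate).
5. Ring order: ring A (bought methylcyclohexane), then ring B (annulated cyclohexane), then the ten‑membered carbocycle by cleaving the A/B bond, then the lactone.

Assumption: atoms carry germacranolide numbers (C1=C10 ring alkene, C14 on C10, C4 methyl carbon, C6 lactone carbinol, C7 ring‑fusion CH, C8 glycolate carbinol, C11=C13 methylene, C12 carboxyl); the target is (4S,6S,7S,8S,1(10)E) with a cis‑fused lactone, and (S)‑3‑methylcyclohexanone is bought as the single enantiomer.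

**Route**

Step 1
Reactants: 1 (S)-3-methylcyclohexan-1-one; 2 acetic anhydride
Product: 3 (5S)-2-acetyl-5-methylcyclohexan-1-one (keto/enol mixture, C2 not defined)
Conditions: Ac2O, BF3·OEt2, TsOH (cat.), 23 °C; then NaOAc, MeOH/H2O, reflux
Reagents that add atoms: none
Why: BF3‑promoted C‑acetylation of the ketone enol (Claisen‑type acylation) is steered by the stable BF2 diketonate to the less hindered α‑carbon C1, away from the methyl‑bearing side, and leaves the C4 stereocentre untouched.

Step 2
Reactants: 3 (5S)-2-acetyl-5-methylcyclohexan-1-one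
Product: 4 triethyl{[(5S)-5-methyl-2-{1-[(triethylsilyl)oxy]ethenyl}cyclohex-1-en-1-yl]oxy}silane
Conditions: TESOTf (2.3 equiv), Et3N, Et2O, 0 → 23 °C
Reagents that add atoms: triethylsilyl trifluoromethanesulfonate, CC[Si](CC)(CC)OS(=O)(=O)C(F)(F)F
Why: Double O‑silylation of the 1,3‑diketone (soft enolisation, second deprotonation at the acetyl methyl group) gives the cross‑conjugated 1,3‑bis(silyloxy)diene of the Chan type.

Step 3
Reactants: 5 2,2-dimethoxyacetaldehyde (60% aqueous solution); 6 propan-2-yl prop-2-enoate (isopropyl acrylate)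
Product: 7 propan-2-yl 3-hydroxy-4,4-dimethoxy-2-methylidenebutanoate (racemic)
Conditions: DABCO (0.5 equiv), dioxane/H2O, 23 °C
Reagents that add atoms: none
Why: Morita–Baylis–Hillman reaction of an activated α‑alkoxy aldehyde with an acrylate; the carbinol centre is racemic and is destroyed in the next step.

Step 4
Reactants: 7 propan-2-yl 3-hydroxy-4,4-dimethoxy-2-methylidenebutanoate
Product: 9 propan-2-yl (2Z)-2-(bromomethyl)-4-oxobut-2-enoate, via bromo acetal 8 (not isolated)
Conditions: PBr3 (0.4 equiv), Et2O, 0 °C; then 2 M HCl (aq), THF, 23 °C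
Reagents that add atoms: phosphorus tribromide, BrP(Br)Br; water, O
Why: SN2′ bromination of the Baylis–Hillman alcohol gives the thermodynamic (Z)-2-(bromomethyl)enoate (CH2Br cis to the C4 substituent, ester trans), and acid hydrolysis of the acetal frees the aldehyde, which cannot lactolise because it is trans to the ester.

Step 5
Reactants: 4 the bis(triethylsilyl) dienol ether; 9 propan-2-yl (2Z)-2-(bromomethyl)-4-oxobut-2-enoate
Product: 11 propan-2-yl (2Z,4S)-2-(bromomethyl)-6-[(4S)-4-methyl-2-oxocyclohexyl]-6-oxo-4-(triethylsilyloxy)hex-2-enoate, via bis-silyl aldol adduct 10 (not isolated)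
Conditions: Ti(OiPr)4 (10 mol %), (S)-BINOL (10 mol %), 4 Å MS, THF, −78 → −20 °C; then pH 7 buffer, SiO2
Reagents that add atoms: none
Why: Catalytic asymmetric vinylogous Mukaiyama aldol: the terminal diene carbon (C9) adds to the aldehyde under control of the chiral Ti(OiPr)4/BINOL catalyst, which sets the C8 carbinol as (S) independently of the remote C4 methyl (the antipodal ligand is used if Mosher analysis shows the opposite sense); silyl transfer leaves C8 as its TES ether, and the labile vinylogous silyl ester is hydrolysed on work‑up.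

Step 6
Reactants: 11 the δ‑silyloxy 1,3‑diketone allylic bromide
Product: 12 propan-2-yl 2-[(1R,2S,4aS,7S,8aR)-8a-hydroxy-7-methyl-4-oxo-2-(triethylsilyloxy)decahydronaphthalen-1-yl]prop-2-enoate (cis‑fused; angular OH cis to the acrylate, acrylate trans to OTES)
Conditions: In powder (2 equiv), THF/H2O (3:1), 0.01 M, 23 °C
Reagents that add atoms: none
Why: Intramolecular indium Barbier allylation of the 2‑(bromomethyl)acrylate type, tolerant of water and of the enolisable diketone: the allylindium attacks through its γ‑carbon C7 the C6 carbonyl of the chelated keto tautomer (acyl group equatorial), axial attack gives the cis‑fused decalin, and a chair transition state with the C8 silyloxy group equatorial plus allylic 1,3‑strain places the acrylate on C7 equatorial and trans to C8–O (C4 and C8 are matched for this chair), while the isopropyl ester resists lactonisation.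

Step 7
Reactants: 12 the cis‑fused decalin ketol
Product: 16 propan-2-yl (4S,7R,8S,1(10)E)-8,14-dihydroxy-6-oxogermacra-1(10),11(13)-dien-12-oate, via chlorohydrin alkoxide 13 (not isolated), via spiro-epoxide 14 (not isolated), via TES-protected cyclodecenone 15 (not isolated)
Conditions: ICH2Cl (2.5 equiv), MeLi·LiBr (2.4 equiv), THF, −78 °C; then Ti(OiPr)4 (1.5 equiv), −78 → 23 °C; then 1 M HCl (aq), THF, 0 °C
Reagents that add atoms: chloroiodomethane, ClCI
Why: Proposed new method: a one‑flask carbenoid methylene transfer/Grob ring expansion in which LiCH2Cl (far faster with the C10 ketone than with the conjugated isopropyl ester at −78 °C) is delivered from a mixed aggregate with the angular C6–OLi to the face syn to that oxygen, the chlorohydrin alkoxide closes to a spiro‑epoxide whose C10–O bond is equatorial and antiperiplanar to the C1–C6 ring‑fusion bond, and the C6 alkoxide on tetravalent titanium (which also activates the oxirane) then expels the epoxide oxygen so that the shared bond breaks and the two six‑membered rings become one ten‑membered ring with C6=O, the C14 carbinol and the ring‑cis C1=C10 alkene (C2 is axial on ring B in the reacting chair, so C2 and C9 end up cis, descriptor E); the closest known reactions are halomethyllithium epoxidation of ketones and the titanium‑mediated epoxy alcohol (Wharton–Grob) fragmentation, which have not been combined or used to turn a decalin ketol into a cyclodecenone; dilute acid removes the TES ether.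

Step 8
Reactants: 16 the dihydroxy keto ester
Product: 17 propan-2-yl (4S,7R,8S,1(10)E)-14-acetoxy-8-hydroxy-6-oxogermacra-1(10),11(13)-dien-12-oate
Conditions: AcCl (1.1 equiv), 2,4,6-collidine, CH2Cl2, −78 °C
Reagents that add atoms: acetyl chloride, CC(Cl)=O
Why: Chemoselective acetylation of the unhindered primary allylic alcohol in the presence of the hindered secondary aldol hydroxyl, under conditions too weakly basic for retro‑aldol, β‑elimination or C7 epimerisation.

Step 9
Reactants: 17 the C14 acetate β‑hydroxy ketone; 18 2-[(tert-butyldimethylsilyl)oxy]acetaldehyde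
Product: 21 the target (4S,6S,7S,8S,1(10)E)-14-acetoxy-8-(hydroxyacetoxy)germacra-1(10),11(13)-dien-12,6-olide, via Tishchenko monoester 19 (not isolated), via TBS-protected lactone 20 (not isolated)
Conditions: SmI2 (0.3 equiv, premixed with 18), 18 (4 equiv), THF, −10 °C; then HF·pyridine, THF, 0 → 23 °C
Reagents that add atoms: none
Why: Evans–Tishchenko reduction: the C8 hydroxyl forms a samarium‑bound hemiacetal with 18 and passes its hydride intramolecularly to the C6 ketone through a six‑membered chair, which sets C6 1,3‑anti to C8–O (6S) and leaves C8 as the silyl‑protected glycolate; the new C6 alkoxide closes the cis‑fused α‑methylene γ‑lactone on the isopropyl ester, and HF·pyridine removes the TBS group.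

**Compound list**

1 | (S)-3-methylcyclohexan-1-one | C[C@H]1CCCC(=O)C1 | starting material
2 | acetic anhydride | CC(=O)OC(C)=O | starting material
3 | (5S)-2-acetyl-5-methylcyclohexan-1-one | CC(=O)C1CC[C@H](C)CC1=O | intermediate
4 | triethyl{[(5S)-5-methyl-2-{1-[(triethylsilyl)oxy]ethenyl}cyclohex-1-en-1-yl]oxy}silane | C=C(O[Si](CC)(CC)CC)C1=C(O[Si](CC)(CC)CC)C[C@@H](C)CC1 | intermediate
5 | 2,2-dimethoxyacetaldehyde | COC(OC)C=O | starting material
6 | propan-2-yl prop-2-enoate | C=CC(=O)OC(C)C | starting material
7 | propan-2-yl 3-hydroxy-4,4-dimethoxy-2-methylidenebutanoate (racemic) | C=C(C(O)C(OC)OC)C(=O)OC(C)C | intermediate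
8 | propan-2-yl (2Z)-2-(bromomethyl)-4,4-dimethoxybut-2-enoate | COC(OC)/C=C(\CBr)C(=O)OC(C)C | intermediate (not isolated)
9 | propan-2-yl (2Z)-2-(bromomethyl)-4-oxobut-2-enoate | O=C/C=C(\CBr)C(=O)OC(C)C | intermediate
10 | propan-2-yl (2Z,4S)-2-(bromomethyl)-6-[(4S)-4-methyl-2-(triethylsilyloxy)cyclohex-1-en-1-yl]-6-oxo-4-(triethylsilyloxy)hex-2-enoate | CC(C)OC(=O)/C(CBr)=C/[C@@H](O[Si](CC)(CC)CC)CC(=O)C1=C(O[Si](CC)(CC)CC)C[C@@H](C)CC1 | intermediate (not isolated)
11 | propan-2-yl (2Z,4S)-2-(bromomethyl)-6-[(4S)-4-methyl-2-oxocyclohexyl]-6-oxo-4-(triethylsilyloxy)hex-2-enoate (ring C1 epimers/enol) | CC(C)OC(=O)/C(CBr)=C/[C@@H](O[Si](CC)(CC)CC)CC(=O)C1CC[C@H](C)CC1=O | intermediate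
12 | propan-2-yl 2-[(1R,2S,4aS,7S,8aR)-8a-hydroxy-7-methyl-4-oxo-2-(triethylsilyloxy)decahydronaphthalen-1-yl]prop-2-enoate | C=C(C(=O)OC(C)C)[C@@H]1[C@@H](O[Si](CC)(CC)CC)CC(=O)[C@H]2CC[C@H](C)C[C@@]12O | intermediate
13 | C10 chlorohydrin of 12 (lithium alkoxide in the flask; CH2Cl axial, cis to the angular OH) | C=C(C(=O)OC(C)C)[C@@H]1[C@@H](O[Si](CC)(CC)CC)C[C@](O)(CCl)[C@H]2CC[C@H](C)C[C@@]12O | intermediate (not isolated)
14 | C10 spiro-epoxide of 12 (oxirane O equatorial, trans to the angular OH; C10 is R) | C=C(C(=O)OC(C)C)[C@@H]1[C@@H](O[Si](CC)(CC)CC)C[C@]3(CO3)[C@H]2CC[C@H](C)C[C@@]12O | intermediate (not isolated)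
15 | propan-2-yl (4S,7R,8S,1(10)E)-14-hydroxy-6-oxo-8-(triethylsilyloxy)germacra-1(10),11(13)-dien-12-oate | C=C(C(=O)OC(C)C)[C@@H]1[C@@H](O[Si](CC)(CC)CC)C/C(CO)=C\CC[C@H](C)CC1=O | intermediate (not isolated)
16 | propan-2-yl (4S,7R,8S,1(10)E)-8,14-dihydroxy-6-oxogermacra-1(10),11(13)-dien-12-oate | C=C(C(=O)OC(C)C)[C@@H]1[C@@H](O)C/C(CO)=C\CC[C@H](C)CC1=O | intermediate
17 | propan-2-yl (4S,7R,8S,1(10)E)-14-acetoxy-8-hydroxy-6-oxogermacra-1(10),11(13)-dien-12-oate | C=C(C(=O)OC(C)C)[C@@H]1[C@@H](O)C/C(COC(C)=O)=C\CC[C@H](C)CC1=O | intermediate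
18 | 2-[(tert-butyldimethylsilyl)oxy]acetaldehyde (glycolaldehyde carrying a TBS protecting group) | CC(C)(C)[Si](C)(C)OCC=O | starting material
19 | propan-2-yl (4S,6S,7S,8S,1(10)E)-14-acetoxy-6-hydroxy-8-{[(tert-butyldimethylsilyl)oxy]acetoxy}germacra-1(10),11(13)-dien-12-oate | C=C(C(=O)OC(C)C)[C@@H]1[C@@H](OC(=O)CO[Si](C)(C)C(C)(C)C)C/C(COC(C)=O)=C\CC[C@H](C)C[C@@H]1O | intermediate (not isolated)
20 | (4S,6S,7S,8S,1(10)E)-14-acetoxy-8-{[(tert-butyldimethylsilyl)oxy]acetoxy}germacra-1(10),11(13)-dien-12,6-olide | C=C1C(=O)O[C@H]2C[C@@H](C)CC/C=C(/COC(C)=O)C[C@H](OC(=O)CO[Si](C)(C)C(C)(C)C)[C@@H]12 | intermediate (not isolated)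
21 | (4S,6S,7S,8S,1(10)E)-14-acetoxy-8-(hydroxyacetoxy)germacra-1(10),11(13)-dien-12,6-olide (CNP0156635.1) | C=C1C(=O)O[C@H]2C[C@@H](C)CC/C=C(/COC(C)=O)C[C@H](OC(=O)CO)[C@@H]12 | target

**Step count and risks**

Total steps: 9. Longest linear sequence: 7 (steps 1, 2, 5, 6, 7, 8, 9); steps 3 and 4 form the side branch.

Most likely to fail:

Step 7 (the proposed new ring expansion). Risks are the face of carbenoid attack on C10 (the wrong epoxide cannot fragment to the ring‑cis alkene), lactonisation of the C6 alkoxide onto the ester before fragmentation, and a slow fragmentation. Fallback, from 12 back to 14, all known chemistry: ketol 12 is methylenated at C10 under Takai–Lombardo conditions (Zn, CH2Br2, TiCl4) to the exocyclic alkene F3. The angular hydroxyl is capped as the trimethylsilyl ether F4 (TMSOTf, 2,6‑lutidine). Dimethyldioxirane then epoxidises the electron‑rich 1,1‑disubstituted alkene, not the acrylate, from the open equatorial face anti to the axial silyloxy group, giving epoxide F5. Citric acid in methanol removes only the tertiary TMS ether and returns epoxy alcohol 14, now isolated. It is fragmented with Ti(OiPr)4 (the known epoxy alcohol fragmentation) and desilylated with dilute HCl to 16.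

Step 6 (indium cyclisation onto a 1,3‑diketone carbonyl). Risks are low electrophilicity of the enolised diketone and formation of the trans‑fused or the other cis‑fused ketol. Fallback, from 11 back to 12: the diketone is sulfenylated at the carbon between the carbonyls with N‑(phenylthio)phthalimide and Et3N to give the non‑enolisable 2‑(phenylthio)‑1,3‑diketone F1. The same Barbier closure (In or Zn) now takes place on a true ketone and gives the sulfide ketol F2. SmI2 (2.2 equiv, THF/MeOH, −78 °C) cleaves the C–S bond α to the C10 ketone, and the samarium enolate is protonated on the face of the angular hydroxyl to give the cis‑fused ketol 12.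

Step 9 (Evans–Tishchenko in a ten‑membered ring next to an acrylate). Risks are a ring conformation that disfavours the hydride‑transfer chair, acyl migration and competing reduction by divalent samarium. Fallback, from 17 back to 19: the C8 hydroxyl is esterified with [(tert‑butyldimethylsilyl)oxy]acetic acid (DCC, DMAP cat., 0 °C) to give the keto diester F6. The C6 ketone is then reduced under reagent control with (R)‑Me‑CBS and catecholborane at −78 °C to the 6S alcohol 19. CSA closes the lactone to 20 and HF·pyridine gives 21.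

**Further compounds**

F1 | step 6 | propan-2-yl (2Z,4S)-2-(bromomethyl)-6-[(4S)-4-methyl-2-oxo-1-(phenylsulfanyl)cyclohexyl]-6-oxo-4-(triethylsilyloxy)hex-2-enoate (sulfur-bearing carbon not controlled) | CC(C)OC(=O)/C(CBr)=C/[C@@H](O[Si](CC)(CC)CC)CC(=O)C1(Sc2ccccc2)CC[C@H](C)CC1=O
F2 | step 6 | 4a-(phenylsulfanyl) analogue of ketol 12 (sulfur-bearing carbon not controlled) | C=C(C(=O)OC(C)C)[C@@H]1[C@@H](O[Si](CC)(CC)CC)CC(=O)C2(Sc3ccccc3)CC[C@H](C)C[C@@]12O
F3 | step 7 | C10 exocyclic methylene analogue of 12 (C=O replaced by C=CH2) | C=C(C(=O)OC(C)C)[C@@H]1[C@@H](O[Si](CC)(CC)CC)CC(=C)[C@H]2CC[C@H](C)C[C@@]12O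
F4 | step 7 | trimethylsilyl ether of F3 at the angular hydroxyl | C=C(C(=O)OC(C)C)[C@@H]1[C@@H](O[Si](CC)(CC)CC)CC(=C)[C@H]2CC[C@H](C)C[C@@]12O[Si](C)(C)C
F5 | step 7 | trimethylsilyl ether of spiro-epoxide 14 | C=C(C(=O)OC(C)C)[C@@H]1[C@@H](O[Si](CC)(CC)CC)C[C@]3(CO3)[C@H]2CC[C@H](C)C[C@@]12O[Si](C)(C)C
F6 | step 9 | propan-2-yl (4S,7R,8S,1(10)E)-14-acetoxy-6-oxo-8-{[(tert-butyldimethylsilyl)oxy]acetoxy}germacra-1(10),11(13)-dien-12-oate | C=C(C(=O)OC(C)C)[C@@H]1[C@@H](OC(=O)CO[Si](C)(C)C(C)(C)C)C/C(COC(C)=O)=C\CC[C@H](C)CC1=O
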